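**Retrosynthetic overview**
1. The strategy rests on the dioxane ring O1–C2–C3–O4. C2 is benzylic to the 4-hydroxy-3,5-dimethoxyphenyl ring, so the C2–O1 bond can ionise to a p-quinone methide; C3 (methyl) cannot. Disconnecting O1–C2 therefore leads to the C2-epimeric carbinols 14, which should both converge on the trans ring.
2. 14 comes from desilylation of 13. The C1–aryl bond of 13 is made from the syringyl Grignard reagent 11 and lactol 8, a masked (R)-2-aryloxypropanal.
3. 8 comes from DIBAL half-reduction of hydroxy ester 6. 6 comes from Dakin oxidation of aldehyde 4, which puts the future O1 on ring A.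
4. 4 comes from Mitsunobu coupling of 2 with methyl (S)-lactate (forms O4–C3 with inversion, sets C3 as R). 2 comes from ortho-formylation of eugenol.
5. Ring order: both arenes are bought. The 1,4-dioxane ring is the only ring made; it appears transiently as lactol 8, is opened in step 6, and is closed for good in the last step.

Key step: step 8

Assumption: the trans isomer of a 2-aryl-3-methyl-1,4-benzodioxane, with aryl and methyl both pseudo-equatorial on the half-chair, is taken to be the thermodynamically preferred C2 epimer, so equilibration through the quinone methide should enrich (2R,3R).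

**Step 1**
Reactants: 1 eugenol
Product: 2 5-allyl-2-hydroxy-3-methoxybenzaldehyde
Conditions: MgCl2, Et3N, (CH2O)n, MeCN, reflux; then aq. HCl
Reagents that add atoms: paraformaldehyde (formaldehyde), C=O
Why: Magnesium-mediated ortho-formylation of a phenol (Casnati–Skattebøl): the magnesium phenoxide delivers formaldehyde to the only free ortho carbon, a second formaldehyde oxidises the benzylic alkoxide to the aldehyde by hydride transfer, and the allyl group is not touched.

**Step 2**
Reactants: 2 5-allyl-2-hydroxy-3-methoxybenzaldehyde; 3 methyl (S)-lactate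
Product: 4 methyl (2R)-2-(4-allyl-2-formyl-6-methoxyphenoxy)propanoate
Conditions: PPh3, DIAD, THF, 0 °C → rt
Reagents that add atoms: none
Why: Mitsunobu etherification of the acidic salicylaldehyde phenol with the secondary lactate carbinol is an SN2 displacement at the oxyphosphonium carbon, so (S) inverts to (R) and the future C3 stereocentre is set here.

**Step 3**
Reactants: 4 methyl (2R)-2-(4-allyl-2-formyl-6-methoxyphenoxy)propanoate
Product: 6 methyl (2R)-2-(4-allyl-2-hydroxy-6-methoxyphenoxy)propanoate, via aryl formate 5 (not isolated)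
Conditions: 30% aq. H2O2, cat. H2SO4, MeOH, rt
Reagents that add atoms: hydrogen peroxide, OO
Why: Acid-catalysed Dakin (Baeyer–Villiger-type) oxidation of an ortho-alkoxybenzaldehyde: the hydroperoxide adduct rearranges with migration of the electron-rich aryl group to formate 5, which methanol cleaves to the phenol; hydrogen peroxide without a peracid should not epoxidise the terminal alkene, and methanol matches the methyl ester.

**Step 4**
Reactants: 6 methyl (2R)-2-(4-allyl-2-hydroxy-6-methoxyphenoxy)propanoate
Product: 8 (3R)-7-allyl-5-methoxy-3-methyl-2,3-dihydro-1,4-benzodioxin-2-ol (lactol as both anomers), via open-chain hydroxy aldehyde 7 (not isolated)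
Conditions: DIBAL-H (2.3 equiv), CH2Cl2, −78 °C; MeOH, then aq. Rochelle salt
Reagents that add atoms: none
Why: DIBAL half-reduction of an α-alkoxy ester stops at the chelated aluminium hemiacetal (the first equivalent is consumed by the phenol), and the aldehyde 7 released is trapped by the ortho phenol as the six-membered lactol, which protects it from over-reduction and shields the α-stereocentre from enolisation.

**Step 5**
Reactants: 9 4-bromo-2,6-dimethoxyphenol
Product: 10 (4-bromo-2,6-dimethoxyphenoxy)(tert-butyl)dimethylsilane
Conditions: TBSCl, imidazole, DMF, rt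
Reagents that add atoms: tert-butyldimethylsilyl chloride, C[Si](C)(Cl)C(C)(C)C
Why: Standard imidazole-promoted silylation masks the acidic phenol so that the aryl bromide can be turned into a Grignard reagent.

**Step 6**
Reactants: 8 (3R)-7-allyl-5-methoxy-3-methyl-2,3-dihydro-1,4-benzodioxin-2-ol; 10 (4-bromo-2,6-dimethoxyphenoxy)(tert-butyl)dimethylsilane
Product: 13 (2R)-2-(4-allyl-2-hydroxy-6-methoxyphenoxy)-1-[4-(tert-butyldimethylsilyloxy)-3,5-dimethoxyphenyl]propan-1-ol (both C1 epimers), via arylmagnesium bromide 11 (not isolated), via ring-opened aldehyde magnesium phenoxide 12 (not isolated)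
Conditions: 10 (3.5 equiv), Mg, cat. I2, THF, reflux; then 8, THF, −78 → 0 °C; aq. NH4Cl
Reagents that add atoms: none
Why: Grignard addition to a lactol: one equivalent of 11 deprotonates the lactol, the magnesium lactolate opens to aldehyde 12 with the aryloxide as leaving group, and a second equivalent adds to the aldehyde; no facial control is needed because both carbinol epimers are erased in step 8, and C3 is not a reacting centre.

**Step 7**
Reactants: 13 (2R)-2-(4-allyl-2-hydroxy-6-methoxyphenoxy)-1-[4-(tert-butyldimethylsilyloxy)-3,5-dimethoxyphenyl]propan-1-ol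
Product: 14 (2R)-2-(4-allyl-2-hydroxy-6-methoxyphenoxy)-1-(4-hydroxy-3,5-dimethoxyphenyl)propan-1-ol (both C1 epimers)
Conditions: TBAF, AcOH (1:1), THF, 0 °C
Reagents that add atoms: none
Why: Fluoride cleavage of the aryl silyl ether; the acetic acid buffer keeps the freed 4-hydroxybenzyl alcohol from base-induced quinone-methide chemistry before the controlled closure.

**Step 8**
Reactants: 14 (2R)-2-(4-allyl-2-hydroxy-6-methoxyphenoxy)-1-(4-hydroxy-3,5-dimethoxyphenyl)propan-1-ol
Product: 16 (2R,3R)-7-allyl-2-(4-hydroxy-3,5-dimethoxyphenyl)-5-methoxy-3-methyl-2,3-dihydro-1,4-benzodioxine, via p-quinone methide 15 (not isolated)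
Conditions: CSA (0.2 equiv), 4 Å MS, CH2Cl2 (0.01 M), 0 °C → rt (40 °C if the cis isomer persists)
Reagents that add atoms: none
Why: Acid-promoted loss of water from the 4-hydroxybenzylic alcohol gives p-quinone methide 15 (its O-protonated form is the 4-hydroxy-3,5-dimethoxybenzyl cation), which the ring-A phenol captures by intramolecular oxa-1,6-addition; the closest known reaction type is the acid cyclisation of 8-O-4′ carbinols bearing an ortho phenol to 2-aryl-1,4-benzodioxanes. Both carbinol epimers of 14 give the same planar intermediate, so the C1 configuration of the precursor is erased. The dioxane ring closes 6-exo-trig by attack of the phenol oxygen (future O1) on the exocyclic quinone-methide carbon (future C2); C-alkylation of ring A is excluded because both carbons ortho to the ether oxygen are substituted. The new C2 stereocentre is controlled thermodynamically by the fixed (R)-C3 methyl group: the benzylic C2–O1 aryl ether re-ionises under the same acid, so the mixture should drain to the trans (2R,3R) half-chair with aryl and methyl both pseudo-equatorial. The step needs diastereoselectivity at C2 (secured by this reversibility), chemoselectivity for intramolecular O-capture over capture by another phenol or the allyl alkene (secured by the five-atom tether and high dilution), and retention of C3, whose only escape is E1 loss of H-3 to an enol ether, a path that mild, dry, near-ambient conditions should leave closed.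

**Compound list**
1 | eugenol (4-allyl-2-methoxyphenol) | C=CCc1ccc(O)c(OC)c1 | starting material
2 | 5-allyl-2-hydroxy-3-methoxybenzaldehyde | C=CCc1cc(OC)c(O)c(C=O)c1 | intermediate
3 | methyl (S)-lactate | C[C@H](O)C(=O)OC | starting material
4 | methyl (2R)-2-(4-allyl-2-formyl-6-methoxyphenoxy)propanoate | C=CCc1cc(OC)c(O[C@H](C)C(=O)OC)c(C=O)c1 | intermediate
5 | methyl (2R)-2-[4-allyl-2-(formyloxy)-6-methoxyphenoxy]propanoate (aryl formate, not isolated) | C=CCc1cc(OC)c(O[C@H](C)C(=O)OC)c(OC=O)c1 | intermediate
6 | methyl (2R)-2-(4-allyl-2-hydroxy-6-methoxyphenoxy)propanoate | C=CCc1cc(OC)c(O[C@H](C)C(=O)OC)c(O)c1 | intermediate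
7 | (2R)-2-(4-allyl-2-hydroxy-6-methoxyphenoxy)propanal (open-chain hydroxy aldehyde, not isolated) | C=CCc1cc(OC)c(O[C@H](C)C=O)c(O)c1 | intermediate
8 | (3R)-7-allyl-5-methoxy-3-methyl-2,3-dihydro-1,4-benzodioxin-2-ol (lactol, both anomers) | C=CCc1cc(OC)c2c(c1)OC(O)[C@@H](C)O2 | intermediate
9 | 4-bromo-2,6-dimethoxyphenol | COc1cc(Br)cc(OC)c1O | starting material
10 | (4-bromo-2,6-dimethoxyphenoxy)(tert-butyl)dimethylsilane | COc1cc(Br)cc(OC)c1O[Si](C)(C)C(C)(C)C | intermediate
11 | [4-(tert-butyldimethylsilyloxy)-3,5-dimethoxyphenyl]magnesium bromide (not isolated) | COc1cc([Mg]Br)cc(OC)c1O[Si](C)(C)C(C)(C)C | intermediate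
12 | bromomagnesium 5-allyl-3-methoxy-2-{[(2R)-1-oxopropan-2-yl]oxy}phenoxide (ring-opened aldehyde, not isolated) | C=CCc1cc(OC)c(O[C@H](C)C=O)c(O[Mg]Br)c1 | intermediate
13 | (2R)-2-(4-allyl-2-hydroxy-6-methoxyphenoxy)-1-[4-(tert-butyldimethylsilyloxy)-3,5-dimethoxyphenyl]propan-1-ol (both C1 epimers) | C=CCc1cc(OC)c(O[C@H](C)C(O)c2cc(OC)c(O[Si](C)(C)C(C)(C)C)c(OC)c2)c(O)c1 | intermediate
14 | (2R)-2-(4-allyl-2-hydroxy-6-methoxyphenoxy)-1-(4-hydroxy-3,5-dimethoxyphenyl)propan-1-ol (both C1 epimers) | C=CCc1cc(OC)c(O[C@H](C)C(O)c2cc(OC)c(O)c(OC)c2)c(O)c1 | intermediate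
15 | 4-[(2R)-2-(4-allyl-2-hydroxy-6-methoxyphenoxy)propylidene]-2,6-dimethoxycyclohexa-2,5-dien-1-one (p-quinone methide, not isolated) | C=CCc1cc(OC)c(O[C@H](C)C=C2C=C(OC)C(=O)C(OC)=C2)c(O)c1 | intermediate
16 | (2R,3R)-7-allyl-2-(4-hydroxy-3,5-dimethoxyphenyl)-5-methoxy-3-methyl-2,3-dihydro-1,4-benzodioxine | C=CCc1cc(OC)c2c(c1)O[C@H](c1cc(OC)c(O)c(OC)c1)[C@@H](C)O2 | target

**Step count and risks**
Total steps: 8. Longest linear sequence: 7 steps (steps 1, 2, 3, 4, 6, 7, 8 from eugenol); step 5 is a one-step side branch that joins at step 6.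

Steps most likely to fail:

1. Step 8. The equilibration may stall with the cis C2 epimer still present, the quinone methide may be diverted into intermolecular capture and oligomerisation, or E1 loss of H-3 may erode C3. Fallback: a stereospecific SN2 closure that sets out from 13 and returns at 16. The two carbinol epimers of 13 would be separated by chromatography, and the (1S,2R) erythro epimer F1 would be closed by intramolecular Mitsunobu etherification (PPh3, DIAD, THF, 0 °C), the ring-A phenol displacing the activated benzylic oxygen with inversion to give the silyl-protected trans-benzodioxane F2. TBAF/AcOH in THF would then free the phenol to give 16.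

2. Step 6. The basic Grignard reagent may enolise the transient α-aryloxy aldehyde, which would lower conversion and erode C3. Fallback: an acylation–reduction sequence that sets out from 6 and returns at 13. Ester 6 would be converted with MeNHOMe·HCl and iPrMgCl (THF, −20 °C) into the Weinreb amide F3. Addition of 11 would stop at the chelated tetrahedral adduct and give, after quench, the aryl ketone F4. NaBH4 in MeOH at −20 °C would then give 13 as both epimers, which is all the key step requires.

3. Step 2. Coupling at the phenol flanked by formyl and methoxy groups may be sluggish, and competing pathways at the lactate carbon may cost enantiopurity. Fallback: a sulfonate alkylation that sets out from 2 and 3 and returns at 4. Lactate 3 would be converted with Tf2O and 2,6-lutidine (CH2Cl2, −78 °C) into methyl (S)-2-(trifluoromethylsulfonyloxy)propanoate F5. The potassium phenoxide of 2 (K2CO3, MeCN, 0 °C → rt) would displace the triflate with inversion to give 4.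

**Further compounds**
F1 | step 8 | (1S,2R)-2-(4-allyl-2-hydroxy-6-methoxyphenoxy)-1-[4-(tert-butyldimethylsilyloxy)-3,5-dimethoxyphenyl]propan-1-ol | C=CCc1cc(OC)c(O[C@H](C)[C@@H](O)c2cc(OC)c(O[Si](C)(C)C(C)(C)C)c(OC)c2)c(O)c1
F2 | step 8 | {4-[(2R,3R)-7-allyl-5-methoxy-3-methyl-2,3-dihydro-1,4-benzodioxin-2-yl]-2,6-dimethoxyphenoxy}(tert-butyl)dimethylsilane | C=CCc1cc(OC)c2c(c1)O[C@H](c1cc(OC)c(O[Si](C)(C)C(C)(C)C)c(OC)c1)[C@@H](C)O2
F3 | step 6 | (2R)-2-(4-allyl-2-hydroxy-6-methoxyphenoxy)-N-methoxy-N-methylpropanamide | C=CCc1cc(OC)c(O[C@H](C)C(=O)N(C)OC)c(O)c1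
F4 | step 6 | (2R)-2-(4-allyl-2-hydroxy-6-methoxyphenoxy)-1-[4-(tert-butyldimethylsilyloxy)-3,5-dimethoxyphenyl]propan-1-one | C=CCc1cc(OC)c(O[C@H](C)C(=O)c2cc(OC)c(O[Si](C)(C)C(C)(C)C)c(OC)c2)c(O)c1
F5 | step 2 | methyl (S)-2-(trifluoromethylsulfonyloxy)propanoate | C[C@H](OS(=O)(=O)C(F)(F)F)C(=O)OC
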